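The earlier runs and the new flask stem from a simulated flask for substances that don't exist; the scatter is artificial.

Reagent and substrate leave in equal moles: each turn of the catalyst, on either hand, spends one reagent and makes one product. So I kept the books on the reagent.

in all of them: left-handed substrate 0.71 M; right-handed substrate 0.71 M; free catalyst 3.5 mM; impurity 0.81 mM
- zeta: reagent 0.71 M; run made earlier
- theta: reagent 1.6 M; run made earlier
- flask: reagent 1.06 M; time 15 min

- zeta (time / min: right-handed substrate / %, left-handed substrate / %): 0.667: 45.6, 15.2; 1.33: 40.4, 10.3; 2.00: 41.9, 9.8; 3.00: 42.8, 10.2; 5.00: 41.1, 8.6; 10.0: 40.7, 9.6
- theta (time / min: right-handed substrate / %, left-handed substrate / %): 1.50: 18.1, 0; 3.00: 9.4, 0; 5.00: 3.8, 0; 6.00: 0.9, 0.5; 8.00: 1.1, 0.2; 10.0: 0, 0.5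

(each reading ± 1 percentage point)

* whether the excess of right-handed substrate over left-handed substrate among what is left of the two reaches 98% by 15 min (yes / no)
* the highest excess of right-handed substrate over left-handed substrate among what is left of the two up to 15 min

- free catalyst is single-handed; left-handed substrate and right-handed substrate are mirror images of each other, charged as a racemate, each of them at the stated concentration
- the analysis behind the earlier runs scatters by 1 percentage point, standard deviation
- steps under discussion: free catalyst + left-handed substrate <-> catalyst intermediate A; reagent + catalyst intermediate A -> free catalyst + left-handed product; free catalyst + impurity -> spent catalyst B; free catalyst + right-handed substrate <-> catalyst intermediate B; reagent + catalyst intermediate B -> free catalyst + right-handed product; free catalyst -> spent catalyst A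

For the flask, I took the reagent ceiling C, the reagent charged over both substrates charged, which is the converted share this limiting reagent can pay for: 74.6%. The zeta run's C was 50.0%, and its readings at 10.0 min showed 49.7% converted.

The first entry in my estimated ledger for the flask was left-handed substrate, because the zeta run kept 9.6% of it against 40.7% right-handed. I booked that half of the pooled charge of both substrates to the reagent, and the remaining 24.6% of the pooled charge to right-handed substrate, which left 25.4% of the pooled charge unreacted on paper. I read the selectivity factor s, the logarithm of the share of left-handed substrate kept divided by the logarithm of the share of right-handed substrate kept, from those zeta readings as 8.02. So I reckoned that about 0.431% of the left-handed charge remained, and my estimated excess came to 98.3%, just above 98%. The theta run's right-handed substrate halved in about 1.55 min, far shorter than 15 min, so I expected the flask's books to close in time.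

The forecast said yes, with 98.7% (range 96.8% to 99.5%), taking s near 9; its excess stood higher than mine. On the stall it wrote “The reagent runs out rather than the catalyst dying”.

The flask gave yes: its excess reached 98% at 3.63 min and topped at 98.9%.

    free catalyst + left-handed substrate ⇌ catalyst intermediate A (K = 3.70 L mol⁻¹, k = 590 L mol⁻¹ s⁻¹)
    reagent + catalyst intermediate A → free catalyst + left-handed product (k = 30.0 L mol⁻¹ s⁻¹)
    free catalyst + impurity → spent catalyst B (k = 11000 L mol⁻¹ s⁻¹)
    free catalyst + right-handed substrate ⇌ catalyst intermediate B (K = 1.40 L mol⁻¹, k = 32.0 L mol⁻¹ s⁻¹)
    reagent + catalyst intermediate B → free catalyst + right-handed product (k = 9.80 L mol⁻¹ s⁻¹)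
    free catalyst → spent catalyst A (k = 1.90 × 10⁻⁵ s⁻¹)

At 7.50 min the flask had converted 74.5%, against C of 74.6%, with 0.343% of the reagent's charge left. The theta run's C, 113%, stood above the whole charge, and its right-handed substrate read 0% at 10.0 min. In the flask, the half-life of free catalyst by its turning into spent catalyst A alone was 10 h, much longer than the 3.63 min the excess took to reach 98%, and that step made no difference to the excess at 15 min. Spent catalyst B held 23.1% of the flask's catalyst at 15.0 min, while reagent stood at 0.00574% of its own charge.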